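**Retrosynthetic overview**
1. Fragransin B1 (9) is meso: an oxolane (O1, C2–C5) whose syringyl groups at C2/C5 are cis to each other and trans to the cis-methyls at C3/C4, which is the thermodynamically preferred C2/C5 arrangement for a cis-3,4-dimethyl ring.
2. Enabling feature: C2 and C5 are benzylic carbons, each para to a free phenolic OH of its aryl ring, so a C2–C5 σ-bond (a cyclobutane C2–C3–C4–C5) can be opened by two-electron oxidation to a bis(p-quinone methide) and O1 supplied by water.
3. Key disconnection: O1–C2/O1–C5 ⇒ cyclobutane bis-phenol 5 (anodic 4→5 ring expansion by O-insertion); C2/C5 are set by equilibration, C3/C4 are inherited.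
4. Cyclobutane (the only ring built before the oxolane; both aryl rings are bought) ⇒ head-to-head [2+2] photodimerization of (E)-propenylarene 3, which forms the C3–C4 bond with cis-methyls.
5. 3 ⇒ 4-allyl-2,6-dimethoxyphenol (1) by alkene isomerization and O-silylation.

Key step: step 5

Remark: the target is achiral (meso), so only relative configuration has to be controlled and no enantioselective step is needed; 1 is taken as a commercial material.

**Step 1**
Reactants: 1 4-allyl-2,6-dimethoxyphenol
Product: 2 (E)-2,6-dimethoxy-4-(prop-1-en-1-yl)phenol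
Conditions: RuHCl(CO)(PPh3)3 (1 mol %), toluene, 80 °C
Reagents that add atoms: none
Why: Ru–H-catalysed alkene isomerization (hydrometalation/β-hydride elimination) should move the allyl double bond into conjugation with the arene and give the thermodynamically preferred E alkene, the free phenol being tolerated.

**Step 2**
Reactants: 2 (E)-2,6-dimethoxy-4-(prop-1-en-1-yl)phenol
Product: 3 tert-butyl{2,6-dimethoxy-4-[(E)-prop-1-en-1-yl]phenoxy}dimethylsilane
Conditions: TBSCl, imidazole, DMF, rt to 40 °C
Reagents that add atoms: tert-butyldimethylsilyl chloride (TBSCl), CC(C)(C)[Si](C)(C)Cl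
Why: Standard imidazole-promoted O-silylation of a phenol, which masks the photolabile and oxidisable O–H with a group that is transparent above 290 nm.

**Step 3**
Reactants: 3 tert-butyl{2,6-dimethoxy-4-[(E)-prop-1-en-1-yl]phenoxy}dimethylsilane (two molecules)
Product: 4 (1R,2S,3R,4S)-1,2-bis[4-(tert-butyldimethylsilyloxy)-3,5-dimethoxyphenyl]-3,4-dimethylcyclobutane (meso; aryls cis, methyls cis, each methyl trans to the neighbouring aryl)
Conditions: hν (Hg lamp, Pyrex, λ > 290 nm), degassed cyclohexane (ca. 1 M), 15 °C; recovered E/Z-3 recycled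
Reagents that add atoms: none
Why: Singlet-excimer [2+2] photodimerization of an electron-rich (E)-1-arylpropene, the reaction type known for (E)-anethole and (E)-asarone, should give the head-to-head syn dimer through a sandwich excimer, and the suprafacial addition keeps each methyl trans to its own aryl, which places the two methyls cis (the only relationship that must survive, because the aryl-bearing centres are erased in step 5).

**Step 4**
Reactants: 4 (1R,2S,3R,4S)-1,2-bis[4-(tert-butyldimethylsilyloxy)-3,5-dimethoxyphenyl]-3,4-dimethylcyclobutane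
Product: 5 4,4'-[(1R,2S,3R,4S)-3,4-dimethylcyclobutane-1,2-diyl]bis(2,6-dimethoxyphenol) (meso)
Conditions: TBAF, AcOH, THF, 0 °C, Ar
Reagents that add atoms: none
Why: Fluoride cleavage of aryl silyl ethers, buffered with AcOH so that the electron-rich phenols are not left as air-sensitive phenolates; no stereocentre is touched.

**Step 5**
Reactants: 5 4,4'-[(1R,2S,3R,4S)-3,4-dimethylcyclobutane-1,2-diyl]bis(2,6-dimethoxyphenol)
Product: 9 fragransin B1 = 4,4'-[(2R,3R,4S,5S)-3,4-dimethyloxolane-2,5-diyl]bis(2,6-dimethoxyphenol) (meso), via bis(quinone methide) 6 (not isolated), via hydroxy quinone methide 7 (not isolated), via oxolane epimer mixture 8 (not isolated)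
Conditions: graphite anode, Pt cathode, divided cell, LiClO4 (0.1 M), MeCN/H2O 4:1, controlled potential at the first anodic wave of 5, 2.0 F/mol, 0 °C, Ar; then anolyte held at 40 °C (electrogenerated HClO4) until the epimers converge; NaHCO3
Reagents that add atoms: water, O
Why: Proposed new method: anodic two-electron oxidation of a phenol ring of 5 (phenoxyl radical, then loss of the second electron) is coupled to strain-driven cleavage of the doubly benzylic cyclobutane bond C1–C2, which is para to both OH groups and aligned with both arene π systems, and should release the meso bis(p-quinone methide) 6; water adds 1,6 to one quinone methide (7) and the new benzylic OH closes the oxolane by 5-exo-trig oxa-1,6-addition to the other (8), so the four-membered ring is expanded by one oxygen atom. The closest known reaction types are the mesolytic C–C fragmentation of bibenzyl, arylcyclopropane and donor–acceptor arylcyclobutane radical cations with capture by water, alcohols or O2 under anodic or photoredox conditions, the oxidation of 4-alkyl-2,6-dimethoxyphenols to p-quinone methides, and the water-terminated oxidative 8–8′ dimerization of 4-propenylphenols to 2,5-diaryl-3,4-dimethyltetrahydrofurans, which passes through the same kind of bis(quinone methide). C3 and C4 are not touched and carry over the cis-methyl relationship of 5. C2 and C5 are set under thermodynamic control: as p-hydroxybenzylic ether carbons they ionize reversibly (benzylic cation/quinone methide) under the acid that the oxidation itself liberates, so all C2/C5 epimers of 8 should converge on the isomer with each aryl trans to its neighbouring methyl and the two aryls cis, which is the configuration of 9, and the aryl configuration of the cyclobutane is irrelevant. The step needs C1–C2 and not C1–C4 cleavage, secured because only C1–C2 scission gives two quinone methides, and oxidation of 5 in preference to 9, secured by charge control and by the lower potential and irreversible follow-up expected for the σ-coupled cis-diarylcyclobutane.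

**Compound list**
1 | 4-allyl-2,6-dimethoxyphenol | C=CCc1cc(OC)c(O)c(OC)c1 | starting material
2 | (E)-2,6-dimethoxy-4-(prop-1-en-1-yl)phenol | C/C=C/c1cc(OC)c(O)c(OC)c1 | intermediate
3 | tert-butyl{2,6-dimethoxy-4-[(E)-prop-1-en-1-yl]phenoxy}dimethylsilane | C/C=C/c1cc(OC)c(O[Si](C)(C)C(C)(C)C)c(OC)c1 | intermediate
4 | (1R,2S,3R,4S)-1,2-bis[4-(tert-butyldimethylsilyloxy)-3,5-dimethoxyphenyl]-3,4-dimethylcyclobutane (meso) | COc1cc([C@@H]2[C@H](c3cc(OC)c(O[Si](C)(C)C(C)(C)C)c(OC)c3)[C@@H](C)[C@H]2C)cc(OC)c1O[Si](C)(C)C(C)(C)C | intermediate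
5 | 4,4'-[(1R,2S,3R,4S)-3,4-dimethylcyclobutane-1,2-diyl]bis(2,6-dimethoxyphenol) (meso) | COc1cc([C@@H]2[C@H](c3cc(OC)c(O)c(OC)c3)[C@@H](C)[C@H]2C)cc(OC)c1O | intermediate
6 | 4,4'-[(2R,3S)-2,3-dimethylbutane-1,4-diylidene]bis(2,6-dimethoxycyclohexa-2,5-dien-1-one) (meso bis(p-quinone methide)) | COC1=CC(=C[C@@H](C)[C@@H](C)C=C2C=C(OC)C(=O)C(OC)=C2)C=C(OC)C1=O | intermediate
7 | 4-[4-hydroxy-4-(4-hydroxy-3,5-dimethoxyphenyl)-2,3-dimethylbutylidene]-2,6-dimethoxycyclohexa-2,5-dien-1-one (erythro 2,3-dimethyl, racemic, both carbinol epimers) | COC1=CC(=C[C@@H](C)[C@@H](C)C(O)c2cc(OC)c(O)c(OC)c2)C=C(OC)C1=O | intermediate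
8 | 4,4'-(3,4-cis-dimethyloxolane-2,5-diyl)bis(2,6-dimethoxyphenol), mixture of C2/C5 epimers | COc1cc(C2OC(c3cc(OC)c(O)c(OC)c3)[C@H](C)[C@@H]2C)cc(OC)c1O | intermediate
9 | fragransin B1, 4,4'-[(2R,3R,4S,5S)-3,4-dimethyloxolane-2,5-diyl]bis(2,6-dimethoxyphenol) (meso) | COc1cc([C@H]2O[C@@H](c3cc(OC)c(O)c(OC)c3)[C@H](C)[C@@H]2C)cc(OC)c1O | target

**Step count**
Total steps: 5. Longest linear sequence: 5 steps (1 → 9).

**Steps most likely to fail**

Step 5 (proposed new method). Several processes could divert it:
- over-oxidation of the product phenols, which have a similar redox potential to 5;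
- a second C–C scission of the ring-opened radical (oxidative cycloreversion to propenylphenol units), whose unselective re-coupling would lose the C3/C4 relationship;
- capture of the oxidised phenol by water at the ring carbon instead of fragmentation;
- acid-driven drift to aryltetralins, or C3/C4 epimerization by elimination and re-protonation, during the equilibration.

The fallback uses known chemistry only, sets out from 3 and returns at 9. Oxidative cleavage of the propenyl group (OsO4 cat., NaIO4, 2,6-lutidine, dioxane/H2O) should give 4-(tert-butyldimethylsilyloxy)-3,5-dimethoxybenzaldehyde F1. Addition of EtMgBr (THF, 0 °C) gives 1-[4-(tert-butyldimethylsilyloxy)-3,5-dimethoxyphenyl]propan-1-ol F2, and MnO2 (CH2Cl2) gives the propiophenone F3. Oxidative enolate homocoupling (LDA, THF, −78 °C; then CuCl2, DMF) gives the 2,3-dimethyl-1,4-dione, from which the meso diketone F4 is taken by crystallization, the racemic isomer being recycled by base epimerization. LiAlH4 (THF, 0 °C) gives the meso-derived 1,4-diol F5 as carbinol epimers. Acid-catalysed cyclodehydration under thermodynamic control (CSA, CH2Cl2, rt) gives the bis-TBS ether of the target F6, and TBAF/AcOH gives 9.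

Step 3. E/Z photoisomerization may outrun dimerization, the excimer may give the anti head-to-head dimer with trans-methyls, and conversion may be slow on scale. The fallback replaces the intermolecular dimerization by a templated intramolecular one, sets out from 1 and returns at 5. Two molecules of 1 are joined with 1,3-dichloro-1,1,3,3-tetraisopropyldisiloxane (imidazole, DMF) to the bis(4-allyl-2,6-dimethoxyphenoxy)disiloxane F7. RuHCl(CO)(PPh3)3 (toluene, 80 °C) gives the bis[(E)-propenyl] compound F8. Irradiation (λ > 290 nm, 0.01 M, cyclohexane) should give the disiloxane-bridged cyclobutane F9, because the para–para tether allows only the head-to-head syn union and the intramolecular cycloaddition competes better with isomerization. TBAF/AcOH removes the tether and gives 5.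

Step 4. The liberated electron-rich phenolates may be oxidised by air or oligomerize during fluoride desilylation. The fallback changes the protecting-group strategy to an acid-cleaved acetal, sets out from 2 and returns at 5. MOMCl/iPr2NEt (CH2Cl2) gives the methoxymethyl ether F10. Photodimerization as in step 3 gives the bis-MOM cyclobutane F11. HCl/MeOH (40 °C, Ar) unmasks 5 under acidic, non-oxidising conditions without a phenolate stage.

**Further compounds**
F1 | step 5 | 4-(tert-butyldimethylsilyloxy)-3,5-dimethoxybenzaldehyde | COc1cc(C=O)cc(OC)c1O[Si](C)(C)C(C)(C)C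
F2 | step 5 | 1-[4-(tert-butyldimethylsilyloxy)-3,5-dimethoxyphenyl]propan-1-ol (racemic) | CCC(O)c1cc(OC)c(O[Si](C)(C)C(C)(C)C)c(OC)c1
F3 | step 5 | 1-[4-(tert-butyldimethylsilyloxy)-3,5-dimethoxyphenyl]propan-1-one | CCC(=O)c1cc(OC)c(O[Si](C)(C)C(C)(C)C)c(OC)c1
F4 | step 5 | (2R,3S)-1,4-bis[4-(tert-butyldimethylsilyloxy)-3,5-dimethoxyphenyl]-2,3-dimethylbutane-1,4-dione (meso) | COc1cc(C(=O)[C@H](C)[C@H](C)C(=O)c2cc(OC)c(O[Si](C)(C)C(C)(C)C)c(OC)c2)cc(OC)c1O[Si](C)(C)C(C)(C)C
F5 | step 5 | 1,4-bis[4-(tert-butyldimethylsilyloxy)-3,5-dimethoxyphenyl]-2,3-dimethylbutane-1,4-diol (meso-derived 2,3-dimethyl, carbinol epimers) | COc1cc(C(O)[C@H](C)[C@H](C)C(O)c2cc(OC)c(O[Si](C)(C)C(C)(C)C)c(OC)c2)cc(OC)c1O[Si](C)(C)C(C)(C)C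
F6 | step 5 | (2R,3R,4S,5S)-2,5-bis[4-(tert-butyldimethylsilyloxy)-3,5-dimethoxyphenyl]-3,4-dimethyloxolane (meso) | COc1cc([C@H]2O[C@@H](c3cc(OC)c(O[Si](C)(C)C(C)(C)C)c(OC)c3)[C@H](C)[C@@H]2C)cc(OC)c1O[Si](C)(C)C(C)(C)C
F7 | step 3 | 1,3-bis(4-allyl-2,6-dimethoxyphenoxy)-1,1,3,3-tetraisopropyldisiloxane | C=CCc1cc(OC)c(O[Si](C(C)C)(C(C)C)O[Si](C(C)C)(C(C)C)Oc2c(OC)cc(CC=C)cc2OC)c(OC)c1
F8 | step 3 | 1,3-bis{2,6-dimethoxy-4-[(E)-prop-1-en-1-yl]phenoxy}-1,1,3,3-tetraisopropyldisiloxane | C/C=C/c1cc(OC)c(O[Si](C(C)C)(C(C)C)O[Si](C(C)C)(C(C)C)Oc2c(OC)cc(/C=C/C)cc2OC)c(OC)c1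
F9 | step 3 | disiloxane-bridged cyclobutane: cyclobutane of 4 with the two phenolic oxygens joined by Si(iPr)2–O–Si(iPr)2 (aryls cis, methyls cis, methyls trans to aryls) | COc1cc([C@@H]2[C@H](c3cc(OC)c(O[Si](C(C)C)(C(C)C)O[Si](C(C)C)(C(C)C)O4)c(OC)c3)[C@@H](C)[C@H]2C)cc(OC)c14
F10 | step 4 | 1,3-dimethoxy-2-(methoxymethoxy)-5-[(E)-prop-1-en-1-yl]benzene | C/C=C/c1cc(OC)c(OCOC)c(OC)c1
F11 | step 4 | (1R,2S,3R,4S)-1,2-bis[3,5-dimethoxy-4-(methoxymethoxy)phenyl]-3,4-dimethylcyclobutane (meso) | COCOc1c(OC)cc([C@@H]2[C@H](c3cc(OC)c(OCOC)c(OC)c3)[C@@H](C)[C@H]2C)cc1OC
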